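**Retrosynthetic overview**

1. Ring locants used for the target and all open-chain precursors: C1 bears CO2H, C2=C3 is the Z alkene, C4=C5 the E alkene, C6 is quaternary, C7 is CHMe, C8 and C9 are the CH2 pair, C10 bears CH2OAc.
2. Target 29 ⇐ tert-butyl ester 27 ⇐ open-chain iodide 26, by closing the ten-membered carbocycle (the only ring made; the furan is bought) through the C8–C9 bond in a nickel-catalysed reductive allyl–alkyl coupling, the last C–C bond of the route.
3. Enabling feature: ring C9 is an allylic CH2 on the tetrasubstituted C10=C1 enoate, and C10 carries a second CH2–O carbon (CH2OAc). An open-chain C10(CH2OAc)2 terminus therefore has no alkene geometry, either arm can ionise to the same π-allyl, the other arm is the target's acetate, and the rigid C2=C3 (Z)/C4=C5 (E) diene lets C8 reach only the CH2 terminus.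
4. 26 ⇐ Sonogashira union (C1–C2) of enyne 18 with bromo-enoate 23 (from 2-oxopropane-1,3-diyl diacetate by Wittig olefination and bromination–dehydrobromination), then Z-selective semi-reduction of the C2–C3 alkyne and iodination at C8.
5. 18 ⇐ Ireland–Claisen rearrangement of propanoate 13 (C6–C7 bond; C6, C7 and the E C4=C5 alkene by chirality transfer from the C4 carbinol, which comes from catalytic asymmetric alkynylation of enal 9).

Key step: step 15

Assumption: in step 5 the (S,S)-ProPhenol ligand is taken to give the (R)-carbinol, by analogy with the facial sense of related zinc–ProPhenol additions; the sense is checked by Mosher ester analysis of 12 and the ligand antipode is used if needed.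
Remark: the CIP descriptors at C6/C7 are R/S in the open-chain compounds 16–26 and S/R in the ring compounds 27–29 only because substituent priorities change; no stereocentre is touched after step 7.
Remark: open-chain trienes 25 and 26 are kept at or below 23 °C and used at once, because (Z)-hexatrienes of this type can undergo thermal [1,7]-H shift and 6π-electrocyclisation.

**Route**

Step 1
Reactants: 1 3-(bromomethyl)furan; 2 trimethyl(prop-1-yn-1-yl)silane
Product: 4 [4-(furan-3-yl)but-1-yn-1-yl]trimethylsilane, via lithiated silylpropyne 3 (not isolated)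
Conditions: n-BuLi, THF, −78 to −20 °C; then 1, −78 to 0 °C
Reagents that add atoms: none
Why: Propargylic lithiation of the silyl-capped propyne and SN2 alkylation by the activated furylmethyl bromide; the silyl group directs reaction to the propargyl rather than the allenyl terminus, and no stereocentre is involved.

Step 2
Reactants: 4 [4-(furan-3-yl)but-1-yn-1-yl]trimethylsilane
Product: 5 3-(but-3-yn-1-yl)furan
Conditions: K2CO3 (cat.), MeOH, 23 °C
Reagents that add atoms: none
Why: Base-catalysed methanolysis of the alkynyl C–Si bond (protodesilylation); nothing else in 4 is base-labile.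

Step 3
Reactants: 5 3-(but-3-yn-1-yl)furan
Product: 8 (2E)-5-(furan-3-yl)-3-methylpent-2-en-1-ol, via alkenyldimethylalane 6 (not isolated), via lithium alkenylalanate 7 (not isolated)
Conditions: Me3Al, Cp2ZrCl2 (20 mol%), CH2Cl2, 0 to 23 °C; n-BuLi, THF, −78 °C; (CH2O)n, −78 to 23 °C; aq. KNaC4H4O6
Reagents that add atoms: trimethylaluminium, C[Al](C)C; formaldehyde (as paraformaldehyde), C=O
Why: Zirconium-catalysed syn-carboalumination (Negishi carboalumination) puts CH3 and Al cis across the terminal alkyne, and hydroxymethylation of the alanate with retention fixes the E trisubstituted alkene that later defines the two C6 substituents.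

Step 4
Reactants: 8 (2E)-5-(furan-3-yl)-3-methylpent-2-en-1-ol
Product: 9 (2E)-5-(furan-3-yl)-3-methylpent-2-enal
Conditions: MnO2, CH2Cl2, 23 °C
Reagents that add atoms: none
Why: Chemoselective allylic alcohol oxidation with MnO2 should stop at the enal and leave the E geometry and the furan untouched.

Step 5
Reactants: 9 (2E)-5-(furan-3-yl)-3-methylpent-2-enal; 10 ethynyltrimethylsilane
Product: 12 (3R,4E)-7-(furan-3-yl)-5-methyl-1-(trimethylsilyl)hept-4-en-1-yn-3-ol, via methyl(silylethynyl)zinc 11 (not isolated)
Conditions: Me2Zn, (S,S)-ProPhenol (10 mol%), Ph3PO (20 mol%), toluene, 4 °C; aq. NH4Cl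
Reagents that add atoms: none
Why: Catalytic asymmetric alkynylation of an enal by an alkynylzinc on the dinuclear zinc–ProPhenol catalyst, whose chiral pocket shields one aldehyde face so that the (R)-carbinol at C4 should form.

Step 6
Reactants: 12 (3R,4E)-7-(furan-3-yl)-5-methyl-1-(trimethylsilyl)hept-4-en-1-yn-3-ol
Product: 13 (3R,4E)-7-(furan-3-yl)-5-methyl-1-(trimethylsilyl)hept-4-en-1-yn-3-yl propanoate
Conditions: (EtCO)2O, Et3N, DMAP (cat.), CH2Cl2, 0 to 23 °C
Reagents that add atoms: propanoic anhydride, CCC(=O)OC(=O)CC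
Why: DMAP-catalysed acylation of a secondary alcohol (esterification); the stereocentre is not involved.

Step 7
Reactants: 13 (3R,4E)-7-(furan-3-yl)-5-methyl-1-(trimethylsilyl)hept-4-en-1-yn-3-yl propanoate
Product: 16 (2S,3R,4E)-3-[2-(furan-3-yl)ethyl]-2,3-dimethyl-7-(trimethylsilyl)hept-4-en-6-ynoic acid, via silyl ketene acetal 14 (not isolated), via trimethylsilyl ester 15 (not isolated)
Conditions: LDA (LiN(i-Pr)2), THF–DMPU (4:1), −78 °C; TMSCl, −78 to 23 °C, 12 h; 1 M HCl
Reagents that add atoms: none
Why: Ireland–Claisen rearrangement: enolisation in THF–DMPU should give the ketene acetal with the C-methyl trans to the allylic oxygen, and the chair transition state with the alkynyl group equatorial (enforced by A(1,3) strain with the cis methyl on the alkene) transfers the C4 carbinol chirality to C6 and C7 and gives the E C4=C5 alkene, while the silylated alkyne terminus disfavours the competing propargylic [3,3] shift.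

Step 8
Reactants: 16 (2S,3R,4E)-3-[2-(furan-3-yl)ethyl]-2,3-dimethyl-7-(trimethylsilyl)hept-4-en-6-ynoic acid
Product: 17 (2S,3R,4E)-3-[2-(furan-3-yl)ethyl]-2,3-dimethyl-7-(trimethylsilyl)hept-4-en-6-yn-1-ol
Conditions: LiAlH4, Et2O, 0 to 23 °C; Na2SO4·10H2O
Reagents that add atoms: none
Why: Hydride reduction of the carboxylic acid to the primary alcohol (LiAlH4 reduction); the silyl enyne is not a propargylic alcohol and should not be hydroaluminated, and C7 is not enolisable under these conditions.

Step 9
Reactants: 17 (2S,3R,4E)-3-[2-(furan-3-yl)ethyl]-2,3-dimethyl-7-(trimethylsilyl)hept-4-en-6-yn-1-ol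
Product: 18 (2S,3R,4E)-3-[2-(furan-3-yl)ethyl]-2,3-dimethylhept-4-en-6-yn-1-ol
Conditions: K2CO3, MeOH, 23 °C
Reagents that add atoms: none
Why: Protodesilylation of the alkynylsilane by methoxide frees the terminal alkyne for cross-coupling.

Step 10
Reactants: 19 2-oxopropane-1,3-diyl diacetate; 20 tert-butyl (triphenyl-λ5-phosphanylidene)acetate
Product: 21 tert-butyl 4-(acetyloxy)-3-[(acetyloxy)methyl]but-2-enoate
Conditions: toluene, 80 °C
Reagents that add atoms: none
Why: Wittig olefination of an activated α,α'-diacyloxy ketone by a stabilised ylide; the ketone is symmetric, so the trisubstituted alkene has no geometric isomers.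

Step 11
Reactants: 21 tert-butyl 4-(acetyloxy)-3-[(acetyloxy)methyl]but-2-enoate
Product: 23 tert-butyl 4-(acetyloxy)-3-[(acetyloxy)methyl]-2-bromobut-2-enoate, via dibromide 22 (not isolated)
Conditions: Br2, CH2Cl2, 0 to 23 °C, dark; then Et3N, 0 °C
Reagents that add atoms: bromine, BrBr
Why: Bromination–dehydrobromination: bromine adds across the enoate and the base removes the only acidic hydrogen (α to the ester) with loss of the β-bromide, giving the α-bromo enoate, again without geometric isomers.

Step 12
Reactants: 18 (2S,3R,4E)-3-[2-(furan-3-yl)ethyl]-2,3-dimethylhept-4-en-6-yn-1-ol; 23 tert-butyl 4-(acetyloxy)-3-[(acetyloxy)methyl]-2-bromobut-2-enoate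
Product: 24 tert-butyl 4-(acetyloxy)-3-[(acetyloxy)methyl]-2-[(3E,5R,6S)-5-[2-(furan-3-yl)ethyl]-7-hydroxy-5,6-dimethylhept-3-en-1-yn-1-yl]but-2-enoate
Conditions: Pd(PPh3)2Cl2 (5 mol%), CuI (10 mol%), Et3N, THF, 23 °C
Reagents that add atoms: none
Why: Sonogashira coupling forms the C1–C2 bond; oxidative addition of the electron-poor vinyl bromide to zerovalent palladium should outrun ionisation of the allylic acetates at 23 °C.

Step 13
Reactants: 24 (dienyne above)
Product: 25 tert-butyl 4-(acetyloxy)-3-[(acetyloxy)methyl]-2-[(1Z,3E,5R,6S)-5-[2-(furan-3-yl)ethyl]-7-hydroxy-5,6-dimethylhepta-1,3-dien-1-yl]but-2-enoate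
Conditions: Zn dust activated with Cu(OAc)2 and AgNO3, MeOH–H2O (1:1), 23 °C, dark
Reagents that add atoms: none
Why: Semi-reduction by the zinc–copper–silver couple is specific for conjugated alkynes and delivers both hydrogens cis, which should give the Z C2=C3 alkene without touching the isolated E alkene, the furan or the esters.

Step 14
Reactants: 25 (triene alcohol above)
Product: 26 tert-butyl 4-(acetyloxy)-3-[(acetyloxy)methyl]-2-[(1Z,3E,5R,6S)-5-[2-(furan-3-yl)ethyl]-7-iodo-5,6-dimethylhepta-1,3-dien-1-yl]but-2-enoate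
Conditions: PPh3, I2, imidazole, CH2Cl2, 0 to 20 °C
Reagents that add atoms: iodine, II
Why: Appel-type iodination converts the primary alcohol at C8 into the iodide by SN2 under neutral conditions, at temperatures low enough to protect the (Z)-triene.

Step 15
Reactants: 26 (iodide above)
Product: 27 tert-butyl (1(10)Z,2Z,4E,6S,7R)-10-[(acetyloxy)methyl]-6-[2-(furan-3-yl)ethyl]-6,7-dimethylcyclodeca-1(10),2,4-triene-1-carboxylate
Conditions: NiBr2(dme) (20 mol%), 4,4'-di-tert-butyl-2,2'-bipyridine (24 mol%), Zn dust, MgCl2, pyridine, DMA, 20 °C; 26 added over 12 h (final 2 mM)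
Reagents that add atoms: none
Why: Proposed new method: zerovalent nickel (from NiBr2(dme)/Zn) ionises either of the two equivalent allylic acetates of 26 to a 2-(acetoxymethyl)-π-allylnickel acetate, the primary C8 radical formed from the iodide by nickel-mediated halogen abstraction is captured by that nickel centre, and C(sp3)–C(sp3) reductive elimination at the unsubstituted allyl terminus forms C8–C9 while zinc returns nickel to the zerovalent state; the closest known reaction types are the intermolecular nickel-catalysed reductive (cross-electrophile) allylation of unactivated alkyl halides with allylic acetates or carbonates and the coupling of π-allylnickel halides with alkyl iodides, including nickel-mediated macrocyclic allyl–allyl closures. The ten-membered carbocycle is closed in a formal 10-exo-tet sense at C9 (the departing acetate lies outside the new ring), through an allyl(alkyl)nickel in which C8 and C9 are bridged by the metal. No stereocentre is created and C6/C7 are remote from the reacting atoms; the geometry of the new tetrasubstituted C10=C1 bond is controlled by the ring, because only the π-allyl isomer with the dienyl chain anti can deliver C8 to the CH2 terminus, which puts C9 cis to C2 and the surviving CH2OAc cis to the ester, and syn–anti equilibration of the π-allyl supplies that isomer. Regioselectivity (CH2 terminus, not the fully substituted C1 terminus) is secured by sterics and by the prohibitive strain of the alternative eight-membered ring containing the E C4=C5 bond; the Z C2=C3 and E C4=C5 bonds leave only six rotatable bonds between C8 and C9. Intermolecular coupling is suppressed by syringe-pump addition to 2 mM, and the second acetate of 27 should survive because, once the iodide is consumed, its ionisation is answered only by acetate return. The step is run at 20 °C so that neither the open triene 26 nor the ring triene 27 suffers [1,7]-H shift or 6π-electrocyclisation.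

Step 16
Reactants: 27 (macrocyclic tert-butyl ester above)
Product: 29 (1(10)Z,2Z,4E,6S,7R)-10-[(acetyloxy)methyl]-6-[2-(furan-3-yl)ethyl]-6,7-dimethylcyclodeca-1(10),2,4-triene-1-carboxylic acid (CNP0110626.2), via trimethylsilyl ester 28 (not isolated)
Conditions: TMSOTf, 2,6-lutidine, CH2Cl2, 0 °C; then pH 5 phosphate buffer
Reagents that add atoms: none
Why: Silyl-triflate-mediated cleavage of the tert-butyl ester (loss of 2-methylpropene, lutidine-buffered) and hydrolysis of the silyl ester on work-up should free the acid without the protic acid or base that could attack the furan, the allylic acetate or cause lactonisation onto the CH2OAc carbon.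

**Compound list**

1 | 3-(bromomethyl)furan | BrCc1ccoc1 | starting material
2 | trimethyl(prop-1-yn-1-yl)silane | CC#C[Si](C)(C)C | starting material
3 | [3-(trimethylsilyl)prop-2-yn-1-yl]lithium | [Li]CC#C[Si](C)(C)C | intermediate
4 | [4-(furan-3-yl)but-1-yn-1-yl]trimethylsilane | C[Si](C)(C)C#CCCc1ccoc1 | intermediate
5 | 3-(but-3-yn-1-yl)furan | C#CCCc1ccoc1 | intermediate
6 | [(1E)-4-(furan-3-yl)-2-methylbut-1-en-1-yl]dimethylalane | C[Al](C)/C=C(\C)CCc1ccoc1 | intermediate
7 | lithium butyl[(1E)-4-(furan-3-yl)-2-methylbut-1-en-1-yl]dimethylaluminate | [Li+].CCCC[Al-](C)(C)/C=C(\C)CCc1ccoc1 | intermediate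
8 | (2E)-5-(furan-3-yl)-3-methylpent-2-en-1-ol | OC/C=C(\C)CCc1ccoc1 | intermediate
9 | (2E)-5-(furan-3-yl)-3-methylpent-2-enal | O=C/C=C(\C)CCc1ccoc1 | intermediate
10 | ethynyltrimethylsilane | C#C[Si](C)(C)C | starting material
11 | methyl[(trimethylsilyl)ethynyl]zinc | C[Zn]C#C[Si](C)(C)C | intermediate
12 | (3R,4E)-7-(furan-3-yl)-5-methyl-1-(trimethylsilyl)hept-4-en-1-yn-3-ol | C[Si](C)(C)C#C[C@H](O)/C=C(\C)CCc1ccoc1 | intermediate
13 | (3R,4E)-7-(furan-3-yl)-5-methyl-1-(trimethylsilyl)hept-4-en-1-yn-3-yl propanoate | CCC(=O)O[C@@H](C#C[Si](C)(C)C)/C=C(\C)CCc1ccoc1 | intermediate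
14 | (1Z)-1-{[(3R,4E)-7-(furan-3-yl)-5-methyl-1-(trimethylsilyl)hept-4-en-1-yn-3-yl]oxy}-1-[(trimethylsilyl)oxy]prop-1-ene (C-methyl cis to OSiMe3) | C/C=C(\O[Si](C)(C)C)O[C@@H](C#C[Si](C)(C)C)/C=C(\C)CCc1ccoc1 | intermediate
15 | trimethylsilyl (2S,3R,4E)-3-[2-(furan-3-yl)ethyl]-2,3-dimethyl-7-(trimethylsilyl)hept-4-en-6-ynoate | C[Si](C)(C)C#C/C=C/[C@@](C)(CCc1ccoc1)[C@H](C)C(=O)O[Si](C)(C)C | intermediate
16 | (2S,3R,4E)-3-[2-(furan-3-yl)ethyl]-2,3-dimethyl-7-(trimethylsilyl)hept-4-en-6-ynoic acid | C[Si](C)(C)C#C/C=C/[C@@](C)(CCc1ccoc1)[C@H](C)C(=O)O | intermediate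
17 | (2S,3R,4E)-3-[2-(furan-3-yl)ethyl]-2,3-dimethyl-7-(trimethylsilyl)hept-4-en-6-yn-1-ol | C[Si](C)(C)C#C/C=C/[C@@](C)(CCc1ccoc1)[C@H](C)CO | intermediate
18 | (2S,3R,4E)-3-[2-(furan-3-yl)ethyl]-2,3-dimethylhept-4-en-6-yn-1-ol | C#C/C=C/[C@@](C)(CCc1ccoc1)[C@H](C)CO | intermediate
19 | 2-oxopropane-1,3-diyl diacetate | CC(=O)OCC(=O)COC(C)=O | starting material
20 | tert-butyl (triphenyl-λ5-phosphanylidene)acetate | CC(C)(C)OC(=O)C=P(c1ccccc1)(c1ccccc1)c1ccccc1 | starting material
21 | tert-butyl 4-(acetyloxy)-3-[(acetyloxy)methyl]but-2-enoate | CC(=O)OCC(COC(C)=O)=CC(=O)OC(C)(C)C | intermediate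
22 | tert-butyl 4-(acetyloxy)-3-[(acetyloxy)methyl]-2,3-dibromobutanoate (racemic) | CC(=O)OCC(Br)(COC(C)=O)C(Br)C(=O)OC(C)(C)C | intermediate
23 | tert-butyl 4-(acetyloxy)-3-[(acetyloxy)methyl]-2-bromobut-2-enoate | CC(=O)OCC(COC(C)=O)=C(Br)C(=O)OC(C)(C)C | intermediate
24 | tert-butyl 4-(acetyloxy)-3-[(acetyloxy)methyl]-2-[(3E,5R,6S)-5-[2-(furan-3-yl)ethyl]-7-hydroxy-5,6-dimethylhept-3-en-1-yn-1-yl]but-2-enoate | CC(=O)OCC(COC(C)=O)=C(C#C/C=C/[C@@](C)(CCc1ccoc1)[C@H](C)CO)C(=O)OC(C)(C)C | intermediate
25 | tert-butyl 4-(acetyloxy)-3-[(acetyloxy)methyl]-2-[(1Z,3E,5R,6S)-5-[2-(furan-3-yl)ethyl]-7-hydroxy-5,6-dimethylhepta-1,3-dien-1-yl]but-2-enoate | CC(=O)OCC(COC(C)=O)=C(/C=C\C=C\[C@@](C)(CCc1ccoc1)[C@H](C)CO)C(=O)OC(C)(C)C | intermediate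
26 | tert-butyl 4-(acetyloxy)-3-[(acetyloxy)methyl]-2-[(1Z,3E,5R,6S)-5-[2-(furan-3-yl)ethyl]-7-iodo-5,6-dimethylhepta-1,3-dien-1-yl]but-2-enoate | CC(=O)OCC(COC(C)=O)=C(/C=C\C=C\[C@@](C)(CCc1ccoc1)[C@H](C)CI)C(=O)OC(C)(C)C | intermediate
27 | tert-butyl (1(10)Z,2Z,4E,6S,7R)-10-[(acetyloxy)methyl]-6-[2-(furan-3-yl)ethyl]-6,7-dimethylcyclodeca-1(10),2,4-triene-1-carboxylate | CC(=O)OC/C1=C(C(=O)OC(C)(C)C)/C=C\C=C\[C@@](C)(CCc2ccoc2)[C@H](C)CC1 | intermediate
28 | trimethylsilyl (1(10)Z,2Z,4E,6S,7R)-10-[(acetyloxy)methyl]-6-[2-(furan-3-yl)ethyl]-6,7-dimethylcyclodeca-1(10),2,4-triene-1-carboxylate | CC(=O)OC/C1=C(C(=O)O[Si](C)(C)C)/C=C\C=C\[C@@](C)(CCc2ccoc2)[C@H](C)CC1 | intermediate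
29 | (1(10)Z,2Z,4E,6S,7R)-10-[(acetyloxy)methyl]-6-[2-(furan-3-yl)ethyl]-6,7-dimethylcyclodeca-1(10),2,4-triene-1-carboxylic acid (CNP0110626.2) | CC(=O)OC/C1=C(C(=O)O)/C=C\C=C\[C@@](C)(CCc2ccoc2)[C@H](C)CC1 | target

**Step count and risks**

Total: 16 steps. Longest linear sequence: 14 steps (steps 1–9 and 12–16; steps 10–11 make fragment 23).

Steps most likely to fail:

1. Step 15 (proposed new method). The ring closure may be too slow relative to bimolecular coupling, the alkyl fragment may be lost by β-hydride elimination or hydrodehalogenation at C8, and repeated ionisation may remove the second acetate reductively. The fallback replaces the radical cross-electrophile coupling by a two-electron organometallic closure of the same bond, built from known reaction types. It sets out from 26: direct zinc insertion into the primary iodide (Zn dust, LiCl, THF, 25 °C) gives the alkylzinc iodide F1. F1 is then added slowly to Pd2(dba)3/tri(2-furyl)phosphine in THF–NMP at 20 °C under high dilution. Transmetalation of the alkylzinc to the π-allylpalladium acetate formed from one arm, followed by reductive elimination at the CH2 terminus (palladium-catalysed allylation of an alkylzinc halide, Negishi type), closes C8–C9 and returns to the route at 27.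

2. Step 12. Zerovalent palladium may ionise the allylic acetates, with capture of the π-allyl by the amine or the copper acetylide, or oxidative addition at the tetrasubstituted bromide may stall while 18 dimerises oxidatively. The fallback sets out from 18: stannylation of the terminal alkyne (Bu3SnOMe, 60 °C, removal of MeOH) gives the alkynylstannane F2. F2 is joined to 23 by an amine-free and copper-free Stille coupling (Pd2(dba)3, AsPh3, DMF, 23 °C), which returns to the route at 24.

3. Step 7. Control of the ketene acetal geometry may be incomplete, which erodes the C7 configuration, and part of the material may be diverted into the propargylic [3,3] pathway. The fallback sets C7 separately with an auxiliary, so the enolate geometry no longer matters. It sets out from 12: acetylation (Ac2O, Et3N, DMAP) gives the acetate F3. Ireland–Claisen rearrangement of F3 (LiN(i-Pr)2, TMSCl, THF, −78 to 23 °C, acidic work-up) gives the acid F4, with C6 and the E alkene set by chirality transfer. Activation of F4 as its pivaloyl mixed anhydride (t-BuCOCl, Et3N) and reaction with lithiated (4S)-4-benzyl-1,3-oxazolidin-2-one gives the imide F5. Evans methylation (NaN(SiMe3)2, MeI, THF, −78 °C) places the C7 methyl anti to the benzyl group and gives the methylated imide F6. Reductive removal of the auxiliary (LiBH4, THF–MeOH, 0 °C) returns to the route at 17.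

**Further compounds**

F1 | step 15 | tert-butyl 4-(acetyloxy)-3-[(acetyloxy)methyl]-2-[(1Z,3E,5R,6S)-5-[2-(furan-3-yl)ethyl]-7-(iodozincio)-5,6-dimethylhepta-1,3-dien-1-yl]but-2-enoate | CC(=O)OCC(COC(C)=O)=C(/C=C\C=C\[C@@](C)(CCc1ccoc1)[C@H](C)C[Zn]I)C(=O)OC(C)(C)C
F2 | step 12 | (2S,3R,4E)-3-[2-(furan-3-yl)ethyl]-2,3-dimethyl-7-(tributylstannyl)hept-4-en-6-yn-1-ol | CCCC[Sn](CCCC)(CCCC)C#C/C=C/[C@@](C)(CCc1ccoc1)[C@H](C)CO
F3 | step 7 | (3R,4E)-7-(furan-3-yl)-5-methyl-1-(trimethylsilyl)hept-4-en-1-yn-3-yl acetate | CC(=O)O[C@@H](C#C[Si](C)(C)C)/C=C(\C)CCc1ccoc1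
F4 | step 7 | (3S,4E)-3-[2-(furan-3-yl)ethyl]-3-methyl-7-(trimethylsilyl)hept-4-en-6-ynoic acid | C[Si](C)(C)C#C/C=C/[C@@](C)(CCc1ccoc1)CC(=O)O
F5 | step 7 | (4S)-4-benzyl-3-[(3S,4E)-3-[2-(furan-3-yl)ethyl]-3-methyl-7-(trimethylsilyl)hept-4-en-6-ynoyl]-1,3-oxazolidin-2-one | C[Si](C)(C)C#C/C=C/[C@@](C)(CCc1ccoc1)CC(=O)N1[C@@H](Cc2ccccc2)COC1=O
F6 | step 7 | (4S)-4-benzyl-3-[(2S,3R,4E)-3-[2-(furan-3-yl)ethyl]-2,3-dimethyl-7-(trimethylsilyl)hept-4-en-6-ynoyl]-1,3-oxazolidin-2-one | C[Si](C)(C)C#C/C=C/[C@@](C)(CCc1ccoc1)[C@H](C)C(=O)N1[C@@H](Cc2ccccc2)COC1=O
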